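**Plan**

1. Retrosynthesis: after the silyl ether, the ring C3=C4 double bond and the O1–C6 bond of the 5,6-dihydro-2H-pyran-2-one are cut together. This gives an α-keto carboxylate (O1, C2, C3 and the homoprenyl chain) and a trans-2-alkenylcyclopropyl-triphenylphosphonium salt (C4, C5, C6 and the acetoxy/neryl side chain).
2. Enabling feature: ring atoms C4 (=CH), C5 (CH2) and C6 (CH–O, allylic to the exocyclic C(CH2OAc)=CH alkene) are 1,3-related and can be stored as a cyclopropane with a vinyl donor on C6 and a PPh3+ acceptor on C4. O-attack at C6 releases the strain and leaves the ylide on C4, next to the C3 ketone.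
3. Further cuts: cyclopropane C4–C6 (ylide alkylation), P–C4 (phospha-Michael addition to a divinyl ketone), C6–C(alkene) (vinylalane plus acrolein), alkyne–ester C–C (acetylide acylation), and the 6,7-alkene of nerol.
4. Forward: nerol → C6 aldehyde → alkyne → ynoate → hydroalumination/acrolein adduct → diol → monoacetate → keto phosphonium salt → (S)-alcohol → cyclopropane → [3+3] lactone annulation (the only ring, made in the penultimate step) → desilylation.
5. Stereochemistry: the Z allylic alcohol comes from nerol; the trisubstituted alkene from syn-hydroalumination of the ynoate; the carbinol centre from CBS reduction, inverted once at cyclopropane closure and once at ring opening; the ring alkene is Z by ring constraint.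

Key step: step 13

Remark: the phosphorus-bearing cyclopropane carbon of 17 is drawn trans; its configuration is lost when it becomes the ylide carbon and does not affect the outcome.

**Step 1**
Reactants: 1 nerol [(2Z)-3,7-dimethylocta-2,6-dien-1-ol]
Product: 2 tert-butyl{[(2Z)-3,7-dimethylocta-2,6-dien-1-yl]oxy}diphenylsilane
Conditions: TBDPSCl, imidazole, CH2Cl2, 0 °C to rt
Reagents that add atoms: tert-butyl(chloro)diphenylsilane, CC(C)(C)[Si](Cl)(c1ccccc1)c1ccccc1
Why: Imidazole-mediated silylation of the primary allylic alcohol gives a robust silyl ether that should survive the organometallic, oxidative and mildly acidic steps and is removed last.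

**Step 2**
Reactants: 2 tert-butyl{[(2Z)-3,7-dimethylocta-2,6-dien-1-yl]oxy}diphenylsilane
Product: 4 (4Z)-6-[(tert-butyldiphenylsilyl)oxy]-4-methylhex-4-enal, via 6,7-epoxide 3 (not isolated)
Conditions: mCPBA, CH2Cl2, 0 °C; then H5IO6, THF/H2O, 0 °C
Reagents that add atoms: 3-chloroperbenzoic acid, OOC(=O)c1cccc(Cl)c1
Why: Peracid epoxidation should select the remote, more electron-rich trisubstituted alkene (the 2,3-alkene is deactivated by the allylic oxygen), and periodic acid then cleaves the epoxide through its diol (glycol cleavage) to the aldehyde and acetone without touching the Z alkene.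

**Step 3**
Reactants: 4 (4Z)-6-[(tert-butyldiphenylsilyl)oxy]-4-methylhex-4-enal
Product: 5 tert-butyl{[(2Z)-3-methylhept-2-en-6-yn-1-yl]oxy}diphenylsilane
Conditions: dimethyl (1-diazo-2-oxopropyl)phosphonate, K2CO3, MeOH, 0 °C to rt
Reagents that add atoms: dimethyl (1-diazo-2-oxopropyl)phosphonate, COP(=O)(OC)C(=[N+]=[N-])C(C)=O
Why: Seyferth–Gilbert homologation with the Ohira–Bestmann reagent converts an enolisable aldehyde into the terminal alkyne under mild carbonate conditions.

**Step 4**
Reactants: 5 tert-butyl{[(2Z)-3-methylhept-2-en-6-yn-1-yl]oxy}diphenylsilane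
Product: 7 methyl (6Z)-8-[(tert-butyldiphenylsilyl)oxy]-6-methyloct-6-en-2-ynoate, via lithium acetylide 6 (not isolated)
Conditions: n-BuLi, THF, −78 °C; then ClCO2Me, −78 to 0 °C
Reagents that add atoms: methyl chloroformate, COC(Cl)=O
Why: Deprotonation of the terminal alkyne and C-acylation of the acetylide with a chloroformate is the standard route to 2-ynoates.

**Step 5**
Reactants: 7 methyl (6Z)-8-[(tert-butyldiphenylsilyl)oxy]-6-methyloct-6-en-2-ynoate, 8 acrolein (prop-2-enal)
Product: 10 methyl (2Z,6Z)-8-[(tert-butyldiphenylsilyl)oxy]-2-(1-hydroxyprop-2-en-1-yl)-6-methylocta-2,6-dienoate (racemic), via vinylalane 9 (not isolated)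
Conditions: i-Bu2AlH, N-methylmorpholine N-oxide, THF, 0 °C; then 8, 0 °C to rt; aqueous KNaC4H4O6
Reagents that add atoms: none
Why: Ester-directed syn-hydroalumination puts Al on the α-carbon and H on the β-carbon, so chain and ester end up cis, and the α-aluminoenoate should add 1,2 to acrolein with retention of geometry (vinylalumination, giving a Morita–Baylis–Hillman-type adduct); the carbinol forms racemic and is corrected in steps 8 and 9.

**Step 6**
Reactants: 10 methyl (2Z,6Z)-8-[(tert-butyldiphenylsilyl)oxy]-2-(1-hydroxyprop-2-en-1-yl)-6-methylocta-2,6-dienoate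
Product: 11 (4E,8Z)-10-[(tert-butyldiphenylsilyl)oxy]-4-(hydroxymethyl)-8-methyldeca-1,4,8-trien-3-ol (racemic)
Conditions: i-Bu2AlH (excess), CH2Cl2, −78 to 0 °C; aqueous KNaC4H4O6
Reagents that add atoms: none
Why: Hydride reduction of the conjugated ester with i-Bu2AlH proceeds 1,2 to the primary allylic alcohol and should leave the trisubstituted alkene geometry intact.

**Step 7**
Reactants: 11 (4E,8Z)-10-[(tert-butyldiphenylsilyl)oxy]-4-(hydroxymethyl)-8-methyldeca-1,4,8-trien-3-ol
Product: 12 (2E,6Z)-8-[(tert-butyldiphenylsilyl)oxy]-2-(1-hydroxyprop-2-en-1-yl)-6-methylocta-2,6-dien-1-yl acetate (racemic)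
Conditions: AcCl, 2,4,6-collidine, CH2Cl2, −78 °C
Reagents that add atoms: acetyl chloride, CC(Cl)=O
Why: Acetyl chloride with a hindered pyridine base at low temperature acylates the primary allylic hydroxyl much faster than the hindered secondary bis-allylic one (selective primary acylation).

**Step 8**
Reactants: 12 (2E,6Z)-8-[(tert-butyldiphenylsilyl)oxy]-2-(1-hydroxyprop-2-en-1-yl)-6-methylocta-2,6-dien-1-yl acetate
Product: 14 {(4E,8Z)-4-[(acetyloxy)methyl]-10-[(tert-butyldiphenylsilyl)oxy]-8-methyl-3-oxodeca-4,8-dien-1-yl}triphenylphosphonium tetrafluoroborate, via divinyl ketone 13 (not isolated)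
Conditions: Dess–Martin periodinane, CH2Cl2, 0 °C; filter through silica; then Ph3PH·BF4, MeCN, 0 °C to rt
Reagents that add atoms: triphenylphosphonium tetrafluoroborate, [PH+](c1ccccc1)(c1ccccc1)c1ccccc1.F[B-](F)(F)F
Why: Dess–Martin oxidation erases the racemic carbinol as a cross-conjugated divinyl ketone whose unsubstituted vinyl terminus is the only unhindered Michael position, and this takes up triphenylphosphine under protonation (phospha-Michael addition) to give the β-phosphonio ketone.

**Step 9**
Reactants: 14 {(4E,8Z)-4-[(acetyloxy)methyl]-10-[(tert-butyldiphenylsilyl)oxy]-8-methyl-3-oxodeca-4,8-dien-1-yl}triphenylphosphonium tetrafluoroborate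
Product: 15 {(3S,4E,8Z)-4-[(acetyloxy)methyl]-10-[(tert-butyldiphenylsilyl)oxy]-3-hydroxy-8-methyldeca-4,8-dien-1-yl}triphenylphosphonium tetrafluoroborate
Conditions: (R)-2-methyl-CBS-oxazaborolidine (cat.), catecholborane, CH2Cl2, −78 °C; pH 7 aqueous work-up
Reagents that add atoms: none
Why: In the Corey–Bakshi–Shibata reduction the (R)-oxazaborolidine treats the α-branched alkenyl group as the large and the CH2 group as the small substituent and should deliver hydride to the face that gives the (S)-allylic alcohol, while catecholborane at low temperature spares the alkenes and the acetate.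

**Step 10**
Reactants: 15 {(3S,4E,8Z)-4-[(acetyloxy)methyl]-10-[(tert-butyldiphenylsilyl)oxy]-3-hydroxy-8-methyldeca-4,8-dien-1-yl}triphenylphosphonium tetrafluoroborate
Product: 17 {(1S,2R)-2-[(2Z,6Z)-1-(acetyloxy)-8-[(tert-butyldiphenylsilyl)oxy]-6-methylocta-2,6-dien-2-yl]cyclopropyl}triphenylphosphonium tetrafluoroborate (trans), via allylic mesylate 16 (not isolated)
Conditions: Ms2O, i-Pr2NEt, CH2Cl2, −40 °C; then KN(SiMe3)2 (2.2 equiv), THF, −78 to 0 °C
Reagents that add atoms: none
Why: Mesylation (retention) followed by deprotonation next to phosphorus triggers a 3-exo-tet displacement of the allylic mesylate by the ylide carbon with inversion, the classical ring closure to cyclopropylphosphonium salts, and the less hindered trans salt should result.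

**Step 11**
Reactants: 18 5-bromo-2-methylpent-2-ene, 19 diethyl oxalate
Product: 21 ethyl 6-methyl-2-oxohept-5-enoate, via Grignard reagent 20 (not isolated)
Conditions: Mg, THF, rt; then add to 19 (2 equiv), THF, −78 °C; 1 M HCl
Reagents that add atoms: none
Why: Inverse addition of the homoprenyl Grignard reagent to excess diethyl oxalate at low temperature stops at the α-keto ester because the tetrahedral adduct persists until work-up.

**Step 12**
Reactants: 21 ethyl 6-methyl-2-oxohept-5-enoate
Product: 22 cesium 6-methyl-2-oxohept-5-enoate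
Conditions: CsOH·H2O (1.0 equiv), THF/H2O, 0 °C; freeze-dry
Reagents that add atoms: cesium hydroxide, [Cs+].[OH-]
Why: The activated ester of an α-keto ester is saponified rapidly by one equivalent of hydroxide, which gives the cesium carboxylate directly as the nucleophile for the next step.

**Step 13**
Reactants: 17 {(1S,2R)-2-[(2Z,6Z)-1-(acetyloxy)-8-[(tert-butyldiphenylsilyl)oxy]-6-methylocta-2,6-dien-2-yl]cyclopropyl}triphenylphosphonium tetrafluoroborate, 22 cesium 6-methyl-2-oxohept-5-enoate
Product: 24 (2E,6Z)-8-[(tert-butyldiphenylsilyl)oxy]-6-methyl-2-[(2S)-5-(4-methylpent-3-en-1-yl)-6-oxo-3,6-dihydro-2H-pyran-2-yl]octa-2,6-dien-1-yl acetate, via ylide keto ester 23 (not isolated)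
Conditions: 22 (2 equiv), dry DMF, 4 Å molecular sieves, 60 to 80 °C
Reagents that add atoms: none
Why: Proposed new method: the carboxylate oxygen of 22 attacks the allylic ring carbon of the vinyl (donor)–phosphonium (acceptor) cyclopropane 17 in an SN2-type homoconjugate opening, the ring bond anti to the incoming oxygen breaks, and the electron pair appears on the phosphorus-bearing carbon as ylide 23, which at once olefinates the neighbouring α-keto ester carbonyl (intramolecular Wittig reaction) with loss of Ph3PO. The closest known reaction types are annulations in which an oxygen or carbon nucleophile opens a cyclopropyltriphenylphosphonium salt and the liberated ylide closes a ring by Wittig reaction, and the invertive opening of vinyl-substituted acceptor cyclopropanes by heteroatom nucleophiles. The only ring, the 5,6-dihydro-2H-pyran-2-one, closes in the Wittig stage by attack of the ylide carbon on the ketone carbon within the ester tether (six-membered ring formation), which forces the ring alkene to be Z. The one new stereocentre, the oxygen-bearing ring carbon, is set by inversion at the cyclopropane carbon, so it is controlled by the configuration installed in step 9 and carried through step 10. The step needs attack at the ring carbon and not at the alkene terminus (SN2') or at phosphorus, and needs the opened ylide to olefinate faster than it recloses: the fully substituted neighbouring alkene carbon shields the SN2' position, only the SN2 adduct can reach a six-membered Wittig transition state while any other opened ylide can revert to the cyclopropane, and the dry tetrafluoroborate medium leaves the carboxylate as the only nucleophile. Release of the three-membered ring strain and the irreversible formation of Ph3PO should provide the driving force for the weakly nucleophilic α-keto carboxylate.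

**Step 14**
Reactants: 24 (2E,6Z)-8-[(tert-butyldiphenylsilyl)oxy]-6-methyl-2-[(2S)-5-(4-methylpent-3-en-1-yl)-6-oxo-3,6-dihydro-2H-pyran-2-yl]octa-2,6-dien-1-yl acetate
Product: 25 (2E,6Z)-8-hydroxy-6-methyl-2-[(2S)-5-(4-methylpent-3-en-1-yl)-6-oxo-3,6-dihydro-2H-pyran-2-yl]octa-2,6-dien-1-yl acetate (target)
Conditions: HF·pyridine, pyridine, THF, 0 °C to rt
Reagents that add atoms: none
Why: Buffered fluoride desilylation cleaves the primary silyl ether without base, so the acetate should stay in place and the base-sensitive 6-alkenyl dihydropyranone should not undergo eliminative ring opening.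

**Compound list**

1 | nerol, (2Z)-3,7-dimethylocta-2,6-dien-1-ol | CC(C)=CCC/C(C)=C\CO | starting material
2 | tert-butyl{[(2Z)-3,7-dimethylocta-2,6-dien-1-yl]oxy}diphenylsilane | CC(C)=CCC/C(C)=C\CO[Si](c1ccccc1)(c1ccccc1)C(C)(C)C | intermediate
3 | tert-butyl{[(2Z)-5-(3,3-dimethyloxiran-2-yl)-3-methylpent-2-en-1-yl]oxy}diphenylsilane (racemic 6,7-epoxide) | CC1(C)OC1CC/C(C)=C\CO[Si](c1ccccc1)(c1ccccc1)C(C)(C)C | intermediate
4 | (4Z)-6-[(tert-butyldiphenylsilyl)oxy]-4-methylhex-4-enal | O=CCC/C(C)=C\CO[Si](c1ccccc1)(c1ccccc1)C(C)(C)C | intermediate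
5 | tert-butyl{[(2Z)-3-methylhept-2-en-6-yn-1-yl]oxy}diphenylsilane | C#CCC/C(C)=C\CO[Si](c1ccccc1)(c1ccccc1)C(C)(C)C | intermediate
6 | {(5Z)-7-[(tert-butyldiphenylsilyl)oxy]-5-methylhept-5-en-1-yn-1-yl}lithium | [Li]C#CCC/C(C)=C\CO[Si](c1ccccc1)(c1ccccc1)C(C)(C)C | intermediate
7 | methyl (6Z)-8-[(tert-butyldiphenylsilyl)oxy]-6-methyloct-6-en-2-ynoate | COC(=O)C#CCC/C(C)=C\CO[Si](c1ccccc1)(c1ccccc1)C(C)(C)C | intermediate
8 | acrolein (prop-2-enal) | C=CC=O | starting material
9 | methyl (2E,6Z)-2-[bis(2-methylpropyl)alumanyl]-8-[(tert-butyldiphenylsilyl)oxy]-6-methylocta-2,6-dienoate (Al cis to H-3) | COC(=O)/C(=C\CC/C(C)=C\CO[Si](c1ccccc1)(c1ccccc1)C(C)(C)C)[Al](CC(C)C)CC(C)C | intermediate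
10 | methyl (2Z,6Z)-8-[(tert-butyldiphenylsilyl)oxy]-2-(1-hydroxyprop-2-en-1-yl)-6-methylocta-2,6-dienoate (racemic) | COC(=O)/C(=C\CC/C(C)=C\CO[Si](c1ccccc1)(c1ccccc1)C(C)(C)C)C(O)C=C | intermediate
11 | (4E,8Z)-10-[(tert-butyldiphenylsilyl)oxy]-4-(hydroxymethyl)-8-methyldeca-1,4,8-trien-3-ol (racemic) | OC/C(=C\CC/C(C)=C\CO[Si](c1ccccc1)(c1ccccc1)C(C)(C)C)C(O)C=C | intermediate
12 | (2E,6Z)-8-[(tert-butyldiphenylsilyl)oxy]-2-(1-hydroxyprop-2-en-1-yl)-6-methylocta-2,6-dien-1-yl acetate (racemic) | CC(=O)OC/C(=C\CC/C(C)=C\CO[Si](c1ccccc1)(c1ccccc1)C(C)(C)C)C(O)C=C | intermediate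
13 | (2E,6Z)-8-[(tert-butyldiphenylsilyl)oxy]-6-methyl-2-(prop-2-enoyl)octa-2,6-dien-1-yl acetate | CC(=O)OC/C(=C\CC/C(C)=C\CO[Si](c1ccccc1)(c1ccccc1)C(C)(C)C)C(=O)C=C | intermediate
14 | {(4E,8Z)-4-[(acetyloxy)methyl]-10-[(tert-butyldiphenylsilyl)oxy]-8-methyl-3-oxodeca-4,8-dien-1-yl}triphenylphosphonium tetrafluoroborate | CC(=O)OC/C(=C\CC/C(C)=C\CO[Si](c1ccccc1)(c1ccccc1)C(C)(C)C)C(=O)CC[P+](c1ccccc1)(c1ccccc1)c1ccccc1.F[B-](F)(F)F | intermediate
15 | {(3S,4E,8Z)-4-[(acetyloxy)methyl]-10-[(tert-butyldiphenylsilyl)oxy]-3-hydroxy-8-methyldeca-4,8-dien-1-yl}triphenylphosphonium tetrafluoroborate | CC(=O)OC/C(=C\CC/C(C)=C\CO[Si](c1ccccc1)(c1ccccc1)C(C)(C)C)[C@@H](O)CC[P+](c1ccccc1)(c1ccccc1)c1ccccc1.F[B-](F)(F)F | intermediate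
16 | {(3S,4E,8Z)-4-[(acetyloxy)methyl]-10-[(tert-butyldiphenylsilyl)oxy]-3-[(methanesulfonyl)oxy]-8-methyldeca-4,8-dien-1-yl}triphenylphosphonium tetrafluoroborate | CC(=O)OC/C(=C\CC/C(C)=C\CO[Si](c1ccccc1)(c1ccccc1)C(C)(C)C)[C@@H](OS(C)(=O)=O)CC[P+](c1ccccc1)(c1ccccc1)c1ccccc1.F[B-](F)(F)F | intermediate
17 | {(1S,2R)-2-[(2Z,6Z)-1-(acetyloxy)-8-[(tert-butyldiphenylsilyl)oxy]-6-methylocta-2,6-dien-2-yl]cyclopropyl}triphenylphosphonium tetrafluoroborate (trans) | CC(=O)OC/C(=C\CC/C(C)=C\CO[Si](c1ccccc1)(c1ccccc1)C(C)(C)C)[C@H]2C[C@@H]2[P+](c1ccccc1)(c1ccccc1)c1ccccc1.F[B-](F)(F)F | intermediate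
18 | 5-bromo-2-methylpent-2-ene | CC(C)=CCCBr | starting material
19 | diethyl oxalate | CCOC(=O)C(=O)OCC | starting material
20 | (4-methylpent-3-en-1-yl)magnesium bromide | CC(C)=CCC[Mg]Br | intermediate
21 | ethyl 6-methyl-2-oxohept-5-enoate | CCOC(=O)C(=O)CCC=C(C)C | intermediate
22 | cesium 6-methyl-2-oxohept-5-enoate | CC(C)=CCCC(=O)C(=O)[O-].[Cs+] | intermediate
23 | (3S,4E,8Z)-4-[(acetyloxy)methyl]-10-[(tert-butyldiphenylsilyl)oxy]-8-methyl-1-(triphenyl-λ5-phosphanylidene)deca-4,8-dien-3-yl 6-methyl-2-oxohept-5-enoate | CC(=O)OC/C(=C\CC/C(C)=C\CO[Si](c1ccccc1)(c1ccccc1)C(C)(C)C)[C@H](CC=P(c1ccccc1)(c1ccccc1)c1ccccc1)OC(=O)C(=O)CCC=C(C)C | intermediate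
24 | (2E,6Z)-8-[(tert-butyldiphenylsilyl)oxy]-6-methyl-2-[(2S)-5-(4-methylpent-3-en-1-yl)-6-oxo-3,6-dihydro-2H-pyran-2-yl]octa-2,6-dien-1-yl acetate | CC(=O)OC/C(=C\CC/C(C)=C\CO[Si](c1ccccc1)(c1ccccc1)C(C)(C)C)[C@@H]1CC=C(CCC=C(C)C)C(=O)O1 | intermediate
25 | (2E,6Z)-8-hydroxy-6-methyl-2-[(2S)-5-(4-methylpent-3-en-1-yl)-6-oxo-3,6-dihydro-2H-pyran-2-yl]octa-2,6-dien-1-yl acetate | CC(=O)OC/C(=C\CC/C(C)=C\CO)[C@@H]1CC=C(CCC=C(C)C)C(=O)O1 | target

**Step count and risks**

Total step count: 14 (12 in the main line, 2 for the keto acid salt).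
Longest linear sequence: 12 steps (steps 1 to 10, then 13 and 14, from nerol).

Steps most likely to fail:

Step 13 (carries the label). The ring opening may not start, because the α-keto carboxylate is a weak nucleophile and may condense with itself before the cyclopropane is attacked. The opening may also pass through an ionised allyl cation, with loss of configuration. Fallback with known chemistry, setting out from 15 and returning at 24: the cesium salt 22 is acidified (cold 1 M HCl, extraction) to 6-methyl-2-oxohept-5-enoic acid F1. F1 is coupled to the (S)-alcohol 15 by Steglich esterification (DCC, DMAP cat., CH2Cl2, 0 °C; retention at the carbinol carbon) to give the α-keto ester phosphonium salt F2. Deprotonation (K2CO3, 18-crown-6, CH2Cl2, or KN(SiMe3)2, THF, −78 °C) generates the same ylide 23, and intramolecular Wittig olefination should give 24.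

Step 10. The allylic mesylate may ionise before the ylide closes the ring, helped by the adjacent alkene or by the neighbouring acetate carbonyl; this would cause racemisation or 1,3-transposition. Fallback setting out from 14 and returning at 17: reduction of 14 with the enantiomeric (S)-oxazaborolidine and catecholborane gives the (R)-hydroxy phosphonium salt F3. Appel bromination (CBr4, PPh3, CH2Cl2, −20 °C) installs a covalent, isolable leaving group with inversion, giving the (S)-allylic bromide F4. Ylide formation (KN(SiMe3)2, THF, −78 °C, or aqueous NaOH/CH2Cl2) then closes the cyclopropane with a second inversion to the same salt 17.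

Step 8. The divinyl ketone may polymerise, or triphenylphosphine may add at the acetoxymethyl-substituted enone carbon and expel acetate. Fallback setting out from 12 and returning at 14: chemoselective hydroboration of the monosubstituted vinyl group of 12 (9-BBN, THF; NaBO3·4H2O) gives the 1,3-diol F5. Selective iodination of the primary hydroxyl (I2, PPh3, imidazole, CH2Cl2, 0 °C) gives the iodo alcohol F6. Quaternisation with PPh3 (MeCN, 60 °C) and anion exchange (aqueous NaBF4) give the racemic hydroxy phosphonium salt F7. Dess–Martin oxidation of F7 gives the β-phosphonio ketone 14 without forming the divinyl ketone.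

**Further compounds**

F1 | step 13 | 6-methyl-2-oxohept-5-enoic acid | CC(C)=CCCC(=O)C(=O)O
F2 | step 13 | {(3S,4E,8Z)-4-[(acetyloxy)methyl]-10-[(tert-butyldiphenylsilyl)oxy]-8-methyl-3-[(6-methyl-2-oxohept-5-enoyl)oxy]deca-4,8-dien-1-yl}triphenylphosphonium tetrafluoroborate | CC(=O)OC/C(=C\CC/C(C)=C\CO[Si](c1ccccc1)(c1ccccc1)C(C)(C)C)[C@H](CC[P+](c1ccccc1)(c1ccccc1)c1ccccc1)OC(=O)C(=O)CCC=C(C)C.F[B-](F)(F)F
F3 | step 10 | {(3R,4E,8Z)-4-[(acetyloxy)methyl]-10-[(tert-butyldiphenylsilyl)oxy]-3-hydroxy-8-methyldeca-4,8-dien-1-yl}triphenylphosphonium tetrafluoroborate | CC(=O)OC/C(=C\CC/C(C)=C\CO[Si](c1ccccc1)(c1ccccc1)C(C)(C)C)[C@H](O)CC[P+](c1ccccc1)(c1ccccc1)c1ccccc1.F[B-](F)(F)F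
F4 | step 10 | {(3S,4E,8Z)-4-[(acetyloxy)methyl]-3-bromo-10-[(tert-butyldiphenylsilyl)oxy]-8-methyldeca-4,8-dien-1-yl}triphenylphosphonium tetrafluoroborate | CC(=O)OC/C(=C\CC/C(C)=C\CO[Si](c1ccccc1)(c1ccccc1)C(C)(C)C)[C@@H](Br)CC[P+](c1ccccc1)(c1ccccc1)c1ccccc1.F[B-](F)(F)F
F5 | step 8 | (2E,6Z)-8-[(tert-butyldiphenylsilyl)oxy]-2-(1,3-dihydroxypropyl)-6-methylocta-2,6-dien-1-yl acetate (racemic) | CC(=O)OC/C(=C\CC/C(C)=C\CO[Si](c1ccccc1)(c1ccccc1)C(C)(C)C)C(O)CCO
F6 | step 8 | (2E,6Z)-8-[(tert-butyldiphenylsilyl)oxy]-2-(1-hydroxy-3-iodopropyl)-6-methylocta-2,6-dien-1-yl acetate (racemic) | CC(=O)OC/C(=C\CC/C(C)=C\CO[Si](c1ccccc1)(c1ccccc1)C(C)(C)C)C(O)CCI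
F7 | step 8 | {(4E,8Z)-4-[(acetyloxy)methyl]-10-[(tert-butyldiphenylsilyl)oxy]-3-hydroxy-8-methyldeca-4,8-dien-1-yl}triphenylphosphonium tetrafluoroborate (racemic) | CC(=O)OC/C(=C\CC/C(C)=C\CO[Si](c1ccccc1)(c1ccccc1)C(C)(C)C)C(O)CC[P+](c1ccccc1)(c1ccccc1)c1ccccc1.F[B-](F)(F)F
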